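**Retrosynthetic overview**

1. Target 23 ⇒ (acetylation, N–O cleavage, angeloylation, C11 hydroxylation, lactol oxidation) ⇒ cis-fused lactol ethyl acetal 14, which carries the C8 oxygen as a tetramethylpiperidinyl ether.
2. 14 ⇒ bromoacetal 12 + TEMPO 13: one radical step makes C7–C11 and C8–O. The feature used is the γ-lactone ring O6–C12–C11–C7–C6, cis-fused to the cyclohexane, with the C8 oxygen trans to the C7–C11 bond; this is what a radical tethered to O6 leaves when it adds across a C7=C8 alkene.
3. 12 ⇒ allylic alcohol 10 ⇒ (Wharton transposition, epoxidation anti to isopropenyl, Saegusa–Ito oxidation) ⇒ silyl enol ether 6.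
4. 6 ⇒ (cyclobutane cleavage) ⇒ vinyl adduct 4 ⇒ (1S)-(−)-verbenone 1 + vinyl cuprate; the pinane frame fixes vinyl trans to isopropenyl at C10/C5.
5. Ring order: the cyclohexane is the six-membered ring of verbenone (cyclobutane opened in step 2); the five-membered O-heterocycle is closed in the key step and oxidised to the lactone afterwards.

Key step: step 7

Locants and faces: C10 = C(CH3)(vinyl), C5 = CH(isopropenyl), C6 = CH–O of the lactone, C7 = ring-fusion CH, C8 = CH–O (acetate in the target), C9 = CH2, C11 = lactone C(CH3)(O), C12 = lactone C=O; β is the ring face of the C10 methyl, α that of the C10 vinyl.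

Assumption: (1S)-(−)-verbenone 1 is used in high enantiomeric purity; a lot of low optical purity would be replaced by material from allylic oxidation of enantiopure (−)-α-pinene.

**Route**

Step 1
Reactants: 1 (1S,5S)-(−)-verbenone; 2 vinylmagnesium bromide
Product: 4 (1S,4R,5R)-4,6,6-trimethyl-4-vinylbicyclo[3.1.1]heptan-2-one, via bromomagnesium enolate 3 (not isolated)
Conditions: CuBr·SMe2 (cat.), THF, −40 → 0 °C; 1 M HCl quench
Reagents that add atoms: none
Why: Copper-catalysed conjugate addition of a vinyl Grignard reagent (organocuprate 1,4-addition); the vinyl group reaches C10 from the enone face opposite the gem-dimethyl bridge, so the bicyclic frame sets the quaternary centre with vinyl anti to the carbon that becomes the isopropenyl group.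

Step 2
Reactants: 4 (1S,4R,5R)-4,6,6-trimethyl-4-vinylbicyclo[3.1.1]heptan-2-one
Product: 6 trimethyl{[(4R,5R)-5-methyl-4-(prop-1-en-2-yl)-5-vinylcyclohex-1-en-1-yl]oxy}silane, via iodo silyl enol ether 5 (not isolated)
Conditions: TMSI, CH2Cl2, −20 → 0 °C; then DBU, 0 °C → rt; pentane, cold aq. NaHCO3 wash
Reagents that add atoms: iodotrimethylsilane, C[Si](C)(C)I
Why: Silyl-iodide-promoted heterolytic cleavage of the strained cyclobutane bond α to the ketone (homo-conjugate opening of a cyclobutyl ketone) should give a tertiary iodide and the regiodefined C7=C8 silyl enol ether, and E2 elimination with DBU should take a methyl hydrogen because the ring methine next to the quaternary carbon is shielded; no stereocentre is touched, so vinyl and isopropenyl stay trans.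

Step 3
Reactants: 6 trimethyl{[(4R,5R)-5-methyl-4-(prop-1-en-2-yl)-5-vinylcyclohex-1-en-1-yl]oxy}silane
Product: 7 (4R,5R)-5-methyl-4-(prop-1-en-2-yl)-5-vinylcyclohex-2-en-1-one
Conditions: Pd(OAc)2 (1.1 equiv), MeCN, rt
Reagents that add atoms: none
Why: Saegusa–Ito oxidation; the palladium(II) enolate at C7 can lose only a C6 hydrogen, which gives the C6=C7 enone without touching C5 or C10.

Step 4
Reactants: 7 (4R,5R)-5-methyl-4-(prop-1-en-2-yl)-5-vinylcyclohex-2-en-1-one
Product: 8 (1S,4R,5R,6S)-4-methyl-5-(prop-1-en-2-yl)-4-vinyl-7-oxabicyclo[4.1.0]heptan-2-one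
Conditions: 30% aq. H2O2, NaOH (cat.), MeOH, −10 → 0 °C
Reagents that add atoms: hydrogen peroxide, OO
Why: Weitz–Scheffer nucleophilic epoxidation; hydroperoxide should add to C6 of the only electron-poor alkene anti to the neighbouring β-isopropenyl group on C5 and close the epoxide on the α face, which sets C6 (and, for the moment, C7).

Step 5
Reactants: 8 (1S,4R,5R,6S)-4-methyl-5-(prop-1-en-2-yl)-4-vinyl-7-oxabicyclo[4.1.0]heptan-2-one
Product: 10 (1R,5R,6R)-5-methyl-6-(prop-1-en-2-yl)-5-vinylcyclohex-2-en-1-ol, via epoxy hydrazone 9 (not isolated)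
Conditions: N2H4·H2O, AcOH (cat.), MeOH, 0 °C → rt, under argon
Reagents that add atoms: none
Why: Wharton transposition; the epoxy hydrazone opens to an allylic diazene that loses nitrogen, which moves the alkene to C7=C8 and leaves the C6–O bond of the epoxide intact, so the α-configured C6 carbinol (trans to isopropenyl) is retained.

Step 6
Reactants: 10 (1R,5R,6R)-5-methyl-6-(prop-1-en-2-yl)-5-vinylcyclohex-2-en-1-ol; 11 ethyl 1-propenyl ether (E/Z mixture)
Product: 12 2-bromo-1-ethoxypropyl ether of 10 (2-bromopropanal ethyl acetal on O6; acetal and CHBr centres as mixtures)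
Conditions: NBS, CH2Cl2, −78 → −20 °C
Reagents that add atoms: N-bromosuccinimide, O=C1CCC(=O)N1Br
Why: Haloetherification of an enol ether (bromoacetalisation, the first half of the Ueno–Stork sequence); NBS should activate the electron-rich enol ether far faster than the three isolated alkenes, and the alcohol captures the oxocarbenium ion; the two new centres form as mixtures that are erased later.

Step 7
Reactants: 12 2-bromo-1-ethoxypropyl ether of 10; 13 TEMPO
Product: 14 cis-fused bicyclic lactol ethyl acetal (O6 and C11 α on C6/C7) with 8β-O-(2,2,6,6-tetramethylpiperidin-1-yl), 5β-isopropenyl, 10β-methyl and 10α-vinyl (C11 and acetal carbon as mixtures)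
Conditions: n-Bu3SnH and TEMPO, each added by syringe pump, degassed PhH (dilute), 80 °C
Reagents that add atoms: none
Why: The tributylstannyl radical (formed from the stannane and TEMPO) abstracts bromine to give the secondary C11 radical, which adds 5-exo-trig to C7 of the ring alkene and leaves a secondary C8 radical that couples with TEMPO; this is the Ueno–Stork haloacetal cyclisation ended by nitroxide capture. The tetrahydrofuran ring O6–CH(OEt)–C11–C7–C6 closes in the 5-exo mode and, because the two-atom tether hangs from O6, can only be cis-fused, so C7 takes C11 on the α face that already carries O6. The nitroxide should then reach C8 from the convex β face, anti to the new C7–C11 bond and to the α-vinyl group on C10, which places the C8 oxygen trans to C7–C11. The acetal carbon and C11 form as mixtures, which does no harm because the first becomes the lactone carbonyl and the second is reset by enolate hydroxylation. The step needs ring closure to outrun direct coupling of the C11 radical with TEMPO and needs the ring alkene to be chosen over vinyl and isopropenyl; the fast 3-oxa-5-hexenyl closure together with a low stationary nitroxide concentration (slow addition) should secure the first, and the tether length, which offers only seven-membered modes to the other alkenes, the second.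

Step 8
Reactants: 14 cis-fused lactol ethyl acetal with 8β-O-tetramethylpiperidinyl ether
Product: 15 corresponding lactol (C12 hemiacetal; C11 and C12 as mixtures)
Conditions: 1 M aq. HCl–THF (1:4), rt; NaHCO3 work-up
Reagents that add atoms: water, O
Why: Acid hydrolysis of a mixed cyclic acetal to the lactol; the alkoxyamine and the two terminal alkenes should tolerate dilute acid at room temperature, and no ring stereocentre is involved.

Step 9
Reactants: 15 lactol
Product: 16 cis-fused 6α,12-γ-lactone with 8β-O-(2,2,6,6-tetramethylpiperidin-1-yl) (C11 epimers)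
Conditions: TPAP (cat.), NMO, 4 Å MS, CH2Cl2, rt
Reagents that add atoms: none
Why: Ley–Griffith oxidation of a lactol to the γ-lactone; the hindered alkoxyamine and the alkenes are inert to these conditions.

Step 10
Reactants: 16 cis-fused lactone (C11 epimers)
Product: 18 11-hydroxy lactone (11-OH on the face of H-7, 11-methyl toward C8), via potassium lactone enolate 17 (not isolated)
Conditions: KHMDS, THF, −78 °C; 3-phenyl-2-(phenylsulfonyl)oxaziridine, −78 °C; AcOH quench
Reagents that add atoms: 3-phenyl-2-(phenylsulfonyl)oxaziridine, O=S(=O)(c1ccccc1)N1OC1c1ccccc1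
Why: Enolate oxidation with an N-sulfonyloxaziridine; both C11 epimers give the same enolate, which should take oxygen on the convex face of the cis-fused bicycle (the side of H-7, away from the carbocycle), so the hydroxyl ends cis to H-7 and the methyl cis to C8.

Step 11
Reactants: 18 11-hydroxy lactone; 19 angelic acid [(Z)-2-methylbut-2-enoic acid]
Product: 21 11-O-angelate of 18 (8β-O-tetramethylpiperidinyl ether retained), via lithium alkoxide 20 (not isolated)
Conditions: 19, 2,4,6-trichlorobenzoyl chloride, Et3N, toluene, rt (mixed anhydride); 18, LiHMDS, THF, −78 °C, then the anhydride, −78 → 0 °C; cold 0.5 M HCl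
Reagents that add atoms: none
Why: O-Acylation of a tertiary lithium alkoxide with a Yamaguchi-type mixed anhydride; the alkoxide should attack the less hindered angeloyl carbonyl, and the absence of a nucleophilic amine catalyst together with the low temperature should keep the Z geometry.

Step 12
Reactants: 21 11-O-angelate with 8β-O-tetramethylpiperidinyl ether
Product: 22 8β-hydroxy 11-O-angeloyl lactone
Conditions: Zn dust, AcOH–THF–H2O (3:1:1), 50 °C
Reagents that add atoms: none
Why: Reductive N–O cleavage of an O-alkyl hydroxylamine with zinc in acetic acid should free the C8 alcohol with retention; the α-acyloxy lactone and the angelate are not reduced under these conditions.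

Step 13
Reactants: 22 8β-hydroxy 11-O-angeloyl lactone
Product: 23 target, (3S,3aR,4S,6R,7R,7aS)-4-acetoxy-3,6-dimethyl-2-oxo-7-(prop-1-en-2-yl)-6-vinyloctahydro-1-benzofuran-3-yl (Z)-2-methylbut-2-enoate
Conditions: Ac2O, pyridine, DMAP (cat.), CH2Cl2, 0 °C → rt
Reagents that add atoms: acetic anhydride, CC(=O)OC(C)=O
Why: DMAP-catalysed acetylation of the secondary C8 alcohol; the tertiary C11 oxygen is already esterified and no stereocentre changes.

**Compound list**

1 | (1S,5S)-(−)-verbenone [(1S,5S)-4,6,6-trimethylbicyclo[3.1.1]hept-3-en-2-one] | CC1=CC(=O)[C@H]2C[C@@H]1C2(C)C | starting material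
2 | vinylmagnesium bromide | C=C[Mg]Br | starting material
3 | bromomagnesium enolate of 4 | C=C[C@@]1(C)C=C(O[Mg]Br)[C@H]2C[C@@H]1C2(C)C | intermediate
4 | (1S,4R,5R)-4,6,6-trimethyl-4-vinylbicyclo[3.1.1]heptan-2-one | C=C[C@@]1(C)CC(=O)[C@H]2C[C@@H]1C2(C)C | intermediate
5 | {[(4S,5R)-4-(2-iodopropan-2-yl)-5-methyl-5-vinylcyclohex-1-en-1-yl]oxy}trimethylsilane | C=C[C@@]1(C)CC(O[Si](C)(C)C)=CC[C@@H]1C(C)(C)I | intermediate
6 | trimethyl{[(4R,5R)-5-methyl-4-(prop-1-en-2-yl)-5-vinylcyclohex-1-en-1-yl]oxy}silane | C=C[C@@]1(C)CC(O[Si](C)(C)C)=CC[C@@H]1C(=C)C | intermediate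
7 | (4R,5R)-5-methyl-4-(prop-1-en-2-yl)-5-vinylcyclohex-2-en-1-one | C=C[C@@]1(C)CC(=O)C=C[C@@H]1C(=C)C | intermediate
8 | (1S,4R,5R,6S)-4-methyl-5-(prop-1-en-2-yl)-4-vinyl-7-oxabicyclo[4.1.0]heptan-2-one | C=C[C@@]1(C)CC(=O)[C@H]2O[C@H]2[C@@H]1C(=C)C | intermediate
9 | hydrazone of epoxy ketone 8 | C=C[C@@]1(C)CC(=NN)[C@H]2O[C@H]2[C@@H]1C(=C)C | intermediate
10 | (1R,5R,6R)-5-methyl-6-(prop-1-en-2-yl)-5-vinylcyclohex-2-en-1-ol | C=C[C@@]1(C)CC=C[C@@H](O)[C@@H]1C(=C)C | intermediate
11 | ethyl 1-propenyl ether (E/Z mixture) | CC=COCC | starting material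
12 | 2-bromo-1-ethoxypropyl ether of 10 (acetal and CHBr centres as mixtures) | C=C[C@@]1(C)CC=C[C@@H](OC(OCC)C(C)Br)[C@@H]1C(=C)C | intermediate
13 | TEMPO (2,2,6,6-tetramethylpiperidin-1-oxyl) | CC1(C)CCCC(C)(C)N1[O] | starting material
14 | cis-fused lactol ethyl acetal, 6α-O/7α-C11, 8β-O-(2,2,6,6-tetramethylpiperidin-1-yl), 5β-isopropenyl, 10β-methyl, 10α-vinyl (C11 and acetal carbon as mixtures) | C=C[C@@]1(C)C[C@H](ON3C(C)(C)CCCC3(C)C)[C@@H]2[C@@H](OC(OCC)C2C)[C@@H]1C(=C)C | intermediate
15 | lactol corresponding to 14 (C11 and C12 as mixtures) | C=C[C@@]1(C)C[C@H](ON3C(C)(C)CCCC3(C)C)[C@@H]2[C@@H](OC(O)C2C)[C@@H]1C(=C)C | intermediate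
16 | cis-fused 6α,12-lactone with 8β-O-(2,2,6,6-tetramethylpiperidin-1-yl) (C11 epimers) | C=C[C@@]1(C)C[C@H](ON3C(C)(C)CCCC3(C)C)[C@@H]2[C@@H](OC(=O)C2C)[C@@H]1C(=C)C | intermediate
17 | potassium enolate of lactone 16 | C=C[C@@]1(C)C[C@H](ON3C(C)(C)CCCC3(C)C)[C@@H]2[C@@H](OC(O[K])=C2C)[C@@H]1C(=C)C | intermediate
18 | 11-hydroxy lactone (11-OH cis to H-7, 11-methyl cis to C8), 8β-O-tetramethylpiperidinyl ether | C=C[C@@]1(C)C[C@H](ON3C(C)(C)CCCC3(C)C)[C@@H]2[C@@H](OC(=O)[C@@]2(C)O)[C@@H]1C(=C)C | intermediate
19 | angelic acid [(Z)-2-methylbut-2-enoic acid] | C/C=C(/C)C(=O)O | starting material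
20 | lithium alkoxide of 18 | C=C[C@@]1(C)C[C@H](ON3C(C)(C)CCCC3(C)C)[C@@H]2[C@@H](OC(=O)[C@@]2(C)O[Li])[C@@H]1C(=C)C | intermediate
21 | 11-O-angelate of 18 (8β-O-tetramethylpiperidinyl ether) | C=C[C@@]1(C)C[C@H](ON3C(C)(C)CCCC3(C)C)[C@@H]2[C@@H](OC(=O)[C@@]2(C)OC(=O)/C(C)=C\C)[C@@H]1C(=C)C | intermediate
22 | 8β-hydroxy 11-O-angeloyl lactone | C=C[C@@]1(C)C[C@H](O)[C@@H]2[C@@H](OC(=O)[C@@]2(C)OC(=O)/C(C)=C\C)[C@@H]1C(=C)C | intermediate
23 | target, (3S,3aR,4S,6R,7R,7aS)-4-acetoxy-3,6-dimethyl-2-oxo-7-(prop-1-en-2-yl)-6-vinyloctahydro-1-benzofuran-3-yl (Z)-2-methylbut-2-enoate | C=C[C@@]1(C)C[C@H](OC(C)=O)[C@@H]2[C@@H](OC(=O)[C@@]2(C)OC(=O)/C(C)=C\C)[C@@H]1C(=C)C | target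

**Step count and risks**

Total step count: 13. Longest linear sequence: 13 steps (1 → 23).

Steps most likely to fail:

1. Step 7 (key step). The uncyclised C11 radical may couple with the nitroxide, or radicals may take hydrogen from the stannane, before ring closure and oxygen capture are complete. The fallback sets out from alcohol 10 and returns at 14, and it separates ring closure from oxygen capture. N-Iodosuccinimide and enol ether 11 should give the 2-iodo-1-ethoxypropyl ether of 10, F1. Iodine atom-transfer cyclisation (hexabutylditin, visible light, benzene) should close the same cis-fused ring with no nitroxide present and leave the bicyclic C8 iodide, F2. Tributyltin hydride with TEMPO then regenerates the C8 radical, which can only couple with the nitroxide on the β face, to give 14.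

2. Step 11. Acylation of the congested tertiary alkoxide may be slow, and the activated angeloyl donor may isomerise from Z to E. The fallback sets out from 18 and returns at 21, and it builds the alkene on the ester instead of transferring it. The lithium alkoxide is acylated with 2-[bis(2,2,2-trifluoroethoxy)phosphoryl]propanoyl chloride to the 11-O-phosphonopropanoate, F3. Still–Gennari olefination (KHMDS, 18-crown-6, acetaldehyde, −78 °C) should then form the Z-2-methylbut-2-enoate and give 21.

3. Step 2. The tertiary cation may rearrange, elimination may go toward the ring, or the silyl enol ether may hydrolyse during isolation. The fallback sets out from 4 and returns at 6, with oxygen capture of the cation and a separate dehydration. Acetolysis of the cyclobutane (BF3·OEt2, Zn(OAc)2, Ac2O) should give the enol acetate tertiary acetate, F4. Methanolysis (K2CO3, MeOH) gives 4-(2-hydroxypropan-2-yl)-3-methyl-3-vinylcyclohexanone, F5. Dehydration with methyl N-(triethylammoniosulfonyl)carbamate gives (3R,4R)-3-methyl-4-(prop-1-en-2-yl)-3-vinylcyclohexan-1-one, F6. Kinetic enolisation at C7, the only unhindered α-position (LDA, TMSCl, THF, −78 °C), returns 6.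

**Further compounds**

F1 | step 7 | 2-iodo-1-ethoxypropyl ether of 10 (acetal and CHI centres as mixtures) | C=C[C@@]1(C)CC=C[C@@H](OC(OCC)C(C)I)[C@@H]1C(=C)C
F2 | step 7 | cis-fused lactol ethyl acetal with iodine at C8 (C8, C11 and acetal carbon as mixtures) | C=C[C@@]1(C)CC(I)[C@@H]2[C@@H](OC(OCC)C2C)[C@@H]1C(=C)C
F3 | step 11 | 11-O-{2-[bis(2,2,2-trifluoroethoxy)phosphoryl]propanoate} of 18 | C=C[C@@]1(C)C[C@H](ON3C(C)(C)CCCC3(C)C)[C@@H]2[C@@H](OC(=O)[C@@]2(C)OC(=O)C(C)P(=O)(OCC(F)(F)F)OCC(F)(F)F)[C@@H]1C(=C)C
F4 | step 2 | 4-(2-acetoxypropan-2-yl)-5-methyl-5-vinylcyclohex-1-en-1-yl acetate | C=C[C@@]1(C)CC(OC(C)=O)=CC[C@@H]1C(C)(C)OC(C)=O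
F5 | step 2 | 4-(2-hydroxypropan-2-yl)-3-methyl-3-vinylcyclohexan-1-one | C=C[C@@]1(C)CC(=O)CC[C@@H]1C(C)(C)O
F6 | step 2 | (3R,4R)-3-methyl-4-(prop-1-en-2-yl)-3-vinylcyclohexan-1-one | C=C[C@@]1(C)CC(=O)CC[C@@H]1C(=C)C
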